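If this flask is run again, free [E] is the concentration to watch, as Z goes by the step Z + E ⇌ G + L (K2 = 4.06, k2 = 0.280 /M/s), whose forward rate carries [E] as a factor.

Z 0.10 M; X 7.1 mM (held); time 12 s

1. the concentration of E at which the part of the Z that has reacted at 12 s is just 95%, in M

    E + G ⇌ E.G, settled at all times (K1 = 230 /M)
    Z + E ⇌ G + L (K2 = 4.06, k2 = 0.280 /M/s)
    G + Q ⇌ G.Q (K3 = 4300 /M, k3 = 13.6 /M/s)
    X ⇌ Q, rate k4*(csat - [Q]) (k4 = 1.14 /s, csat = 7.1 mM)

- at the start none of Q is dissolved
- the amount of E is what is sought; it is there from the start
- run time (flask): 12 s

For a steady [E], Z is a pseudo-first-order reactant, and the logarithm of its starting over its remaining amount equals the rate constant times [E] times the time. So [E] must stand at 0.892 M, which is the mean free E, the steady [E] that brings the wanted part of Z to reaction in the given time.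

But the charge must exceed this level. At the mean free E, the binding constant of E.G times [E] is 205, so nearly all of the G sits as E.G, and each Z reacted costs two E. Averaged over the time, the Z reacted is 0.0683 M. This reckoning sets aside the back step and the capture of G by Q, and adding two E for each of those Z to the mean free E gives a charge of 1.03 M.

The forecast gives 1.03 M, within 1.01 M to 1.05 M, holding that “each Z reacted removes two E”. The simulation gives 1.03 M.

At 12.0 s the relaxation half-life of Z + E and G + L, both ways together, is 2.84 s, short against the run time of 12 s, and the half-life of Z by the forward rate of this step alone is 2.9 s, beside 2.78 s reckoned from the mean free E. Free E stands at 94.5% of the charge at 1.20 s and 81.7% at 12.0 s, so [E] falls from 0.973 M to 0.842 M, on either side of the mean free E of 0.892 M.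

All constants are those of an exercise; the result is computed.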